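(The earlier runs and the new flask stem from a simulated flask from invented constants, noise included.)

Sunday's run and Saturday's run end at nearly the same product ratio, 2.61 and 2.60, although Saturday's run had twice the racemization catalyst.

| setting | Sunday's | Wednesday's | Saturday's | flask |
|---|---|---|---|---|
| left-handed substrate | 0.034 M | 0.075 M | 0.050 M | 0.050 M |
| right-handed substrate | 0.034 M | 0.075 M | 0.050 M | 0.050 M |
| gas | 17 mM (held) | 17 mM (held) | 17 mM (held) | 17 mM (held) |
| racemization catalyst | 2.3 mol% | 2.3 mol% | 4.6 mol% | 2.3 mol% |
| remark | run made earlier | run made earlier | run made earlier |  |
| time |  |  |  | 10 h |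

| run | time / h | left-handed product / % | right-handed product / % |
|---|---|---|---|
| Sunday's | 0.500 | 0.5 | 0 |
| Sunday's | 0.833 | 1.5 | 0.5 |
| Sunday's | 1.33 | 2.6 | 0.4 |
| Sunday's | 2.00 | 5.2 | 2.0 |
| Sunday's | 4.00 | 12.1 | 4.6 |
| Sunday's | 6.00 | 18.8 | 7.2 |
| Wednesday's | 0.500 | 0.7 | 0.2 |
| Wednesday's | 0.833 | 1.2 | 0 |
| Wednesday's | 1.33 | 2.4 | 1.1 |
| Wednesday's | 2.00 | 4.2 | 1.9 |
| Wednesday's | 4.00 | 10.0 | 4.0 |
| Wednesday's | 6.00 | 16.0 | 5.2 |
| Saturday's | 0.500 | 0.7 | 0.8 |
| Saturday's | 1.50 | 3.7 | 0.8 |
| Saturday's | 3.00 | 8.6 | 3.0 |
| Saturday's | 4.00 | 11.5 | 4.3 |
| Saturday's | 6.00 | 17.7 | 6.8 |

(scatter of a reading: 0.3 percentage points)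

- reagent is single-handed; left-handed substrate and right-handed substrate are mirror images of each other, charged as a racemate, each of them at the stated concentration
- at the start none of the gas is in solution
- an excess is the difference of the two amounts in percent of their sum
- an excess is below zero if the other one leads
- the handed part of reagent does not stay in what it makes, so the products of the two hands are mirror images too

- left-handed product and right-handed product together, in percent of the left-handed substrate and right-handed substrate charged together, at 10 h
- excess of left-handed product over right-handed product in the product at 10 h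
- whether the exchange between left-handed substrate and right-handed substrate keeps pace with the reaction: how far the product's excess at 10 h gets from its value without exchange to its value with instant exchange (above 80 % keeps pace, below 20 % hardly takes part, else lags behind)

1. The delay. Saturday's last two readings give a drain time of 23.0 h, the time to convert the whole charge at that pace. Traced back, that line shows a delay of about 0.368 h while gas enters solution, much shorter than the drain time.

2. The exchange. No run measures it directly, so I divide one product's rate by the other's and time drops out: d[left-handed product]/d[right-handed product] = s[left-handed substrate]/[right-handed substrate]. Here s is the hand ratio, the selectivity factor: how much faster the left-handed substrate reacts at equal concentrations. Early on the substrates are nearly equal, so I pool the last reading at or before 2.00 h from each run and get 2.79. This is a rough reading: each amount in it carries a scatter of 0.3 percentage points. Instant exchange keeps the substrates equal, so the excess would be (s−1)/(s+1) = 47.2 %. Without exchange, the excess falls as conversion grows.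

3. The drain. Extending Saturday's line to 10 h gives 41.9 %, and I expect a little less as substrate thins. Saturday's last excess, 44.5 %, is lower than 47.2 %, so I tentatively expect the exchange to lag behind.

The forecast gives 40 %, 45 % and "keeps pace", reasoning: “Doubling the catalyst changes nothing, so exchange keeps pace”. We differ on pace.

The flask gives 39.6 %, 43.6 % and "lags behind", having gone 57 % of the way. It has reacted 39.6 % by 10.0 h, in part because of the time allowed, set beside a tenfold time, together with how slow the uptake of gas as reagent is.

    reagent + left-handed substrate → left-handed product (k = 0.120 M⁻¹ min⁻¹)
    reagent + right-handed substrate → right-handed product (k = 0.0426 M⁻¹ min⁻¹)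
    left-handed substrate + racemization catalyst ⇌ right-handed substrate + racemization catalyst, rate k3*[racemization catalyst]*[left-handed substrate] forward; the back reaction follows from the equilibrium constant (k = 3.54 M⁻¹ min⁻¹)
    gas ⇌ reagent, rate k4*(csat - [reagent]) (kL = 0.0137 min⁻¹)
    reagent + racemization catalyst → spent catalyst (k = 0.112 M⁻¹ min⁻¹)

The passing of left-handed substrate into right-handed substrate, both ways, supplies part of the flask's excess: without that passing, the excess falls from 43.6 % to 38.4 %. The span from there up to 47.2 % is 8.8 points. On this scale, with my rough hand ratio, the flask stands 59.7 % of the way along. The neighbour flask with 3.9 mol% of racemization catalyst reaches 44.9 %, which is 73.9 % of the way on the same scale.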